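Does the average chain in the flask reach 1000 units by 30 min? The average is a ratio of two amounts, each a fraction of the free monomer charged: monomer in chains over chains begun.

| flask | free monomer | pre-initiator | remark | time |
|---|---|---|---|---|
| alder | 0.025 M | 0.50 mM | run made earlier |  |
| elm | 0.10 M | 0.50 mM | run made earlier |  |
| ash | 0.050 M | 0.25 mM | run made earlier |  |
| flask | 0.050 M | 0.50 mM |  | 30 min |

- alder (time / min: monomer in chains / %, free monomer / %): 3.00: 1.3, 96.3; 5.00: 1.8, 95.3; 8.00: 3.5, 94.4; 12.0: 5.6, 92.9; 20.0: 9.4, 88.5; 40.0: 18.1, 79.6
- elm (time / min: monomer in chains / %, free monomer / %): 2.50: 0.9, 99.1; 8.00: 4.3, 95.7; 12.0: 6.0, 93.7; 20.0: 9.7, 89.7; 30.0: 14.4, 84.9; 40.0: 19.2, 80.0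
- ash (time / min: monomer in chains / %, free monomer / %): 3.00: 0.5, 99.0; 5.00: 1.5, 98.4; 10.0: 2.1, 96.6; 20.0: 4.7, 94.7; 40.0: 9.6, 89.7

(scatter of a reading: 0.3 percentage points)

- the average divides the monomer in chains by the number of chains begun, living and dead together
- what was read earlier has a scatter of 0.3 percentage points, one standard deviation
- the earlier runs do not show the number of chains; that part of a forecast is a guess

- whether the average number of monomer units in a chain (chains begun, living or dead) reaches 1000 by 30 min (no / yes)
- average number of monomer units in a chain (chains begun, living or dead) at 30 min

1. From the elm run at 30.0 min I read 0.00518 /min as the growth rate, the fraction of the free monomer joining chains per minute, a pseudo-first-order constant.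

2. At 40.0 min, the alder run, with a quarter of the elm run's monomer, reads 18.1% against 19.2%. With half the pre-initiator, the growth rate gives 9.85% for the ash run, which reads 9.6%. So I expect the flask, with the elm run's pre-initiator, to hold about 14.4% in chains at 30 min.

3. The wanted length in the flask therefore needs chains begun below about 0.0144%, while the flask's pre-initiator is 1.00%, 69.4 times more.

4. The readings of the alder run at 40.0 min leave 2.30% outside both columns, near its pre-initiator, 2.00%. I do not take that gap as a count of chains, so I leave the flask's length open, where the forecast gives one.

The forecast says no, with 14.4 units, from “roughly one monomer held per pre-initiator, suggesting near-complete activation”.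

The flask gives yes, with 1620 units.

    free monomer + initiator → living end + monomer in chains (k = 0.0430 /M/s)
    free monomer + living end → monomer in chains + living end, rate k2*[living end]*[free monomer] (k = 20.0 /M/s)
    pre-initiator ⇌ initiator (K = 2.30, k = 0.0370 /s)
    free monomer + initiator → spent initiator (k = 4.80 /M/s)

At 30.0 min the flask holds living end at 0.00888% of the free monomer charged and spent initiator at 0.991%. With that chain count, the growth rate puts the wanted length at 18.0 min, and the flask reaches it at 18.2 min.

The readings were generated by integration for substances that don't exist.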